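The coupling partner is the reagent here: it meets a racemic substrate, and it can also meet the protic impurity, fall apart, or pair with itself.

| flask | left-handed substrate | coupling partner | protic impurity | right-handed substrate | time |
|---|---|---|---|---|---|
| theta | 33 mM | 12.0 mM | 9.90 mM | 33 mM | 20 min |
| epsilon | 33 mM | 20.0 mM | 9.90 mM | 33 mM | 20 min |
| alpha | 33 mM | 25.0 mM | 9.90 mM | 33 mM | 20 min |
| zeta | 33 mM | 40.0 mM | 9.90 mM | 33 mM | 20 min |
| gamma | 33 mM | 60.0 mM | 9.90 mM | 33 mM | 20 min |

    coupling partner + left-handed substrate → left-handed product (k1 = 1.48 /M/min)
    coupling partner + right-handed substrate → right-handed product (k2 = 0.279 /M/min)
    coupling partner + protic impurity → quenched reagent (k3 = 4.61 /M/min)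
    coupling partner → decomposed reagent (k4 = 0.237 /min)
    2 coupling partner → homo dimer (k5 = 2.71 /M/min)

- coupling partner is single-handed; left-handed substrate and right-handed substrate are mirror images of each other, charged as a racemate, each of them at the stated concentration
- a doubled species enters its step squared and goes two at a time
- "hardly changes" means that all values lie within two and a half points (for a concentration: within two and a half percent of the largest)
- run time (theta): 20 min
- the handed part of coupling partner does not stay in what it makes, so the products of the two hands are mirror images too

* amount of left-handed product at the end, in percent of the left-handed substrate and right-handed substrate together charged for theta, epsilon, alpha, zeta, gamma, in this order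
* how that number moves from the first to the last of them (falls all the way / rises, then falls / rises all the way / hardly changes / falls, then rises)

Two numbers seem not to fit. At the theta charge of coupling partner, a steady partner would take 9.87 mM of left-handed substrate in 20 min, which is less than the 12.0 mM charged. That suggests a flask with a good part of its left-handed substrate turned over. Yet the same run holds 4.74 turnovers of the partner's decomposition against 0.355 turnovers of that substrate.

The second number clears up the first: the partner does not stay at its charge. In my own reckoning the two substrates and the impurity stay at their charges, so the partner is lost at a steady, pseudo-first-order 0.341 /min. That is a lifetime of 2.93 min, shorter than the run, and the run length drops out of the sum. Pairing adds a loss that starts at 0.0650 /min in theta, smaller than the steady one.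

Adding up the partner's whole life gives the turnover count 0.0477: the coupling constant of the left-handed substrate times the partner's concentration, summed over the run. It equals the coupling constant over twice the pairing constant, times the natural logarithm of one plus the ratio of starting pairing loss to steady loss. The left-handed substrate keeps the fraction exp(-count), and it is half of the substrate charged, so the asked number is half of what it loses. That gives 2.33% for theta, and by the same count 3.63% for epsilon, 4.37% for alpha, 6.29% for zeta and 8.36% for gamma. With the steady loss held fixed, the logarithm climbs with every added charge, but more slowly than the charge. The count in gamma is 0.183, larger than in theta, so my row rises all the way.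

The forecast gives 2.36%, 3.7%, 4.45%, 6.4% and 8.6%, a row that rises all the way, because “its time-integrated exposure grows less than proportionally with the charge”. Its first point lies a little over mine.

The flask gives 2.36%, 3.69%, 4.46%, 6.46% and 8.64%, and the row rises all the way. In theta at 1.94 min, the partner's half-life by decomposition is 2.9 min, far shorter than the 82 min of the left-handed substrate by its coupling, and the count of 0.0477 keeps 95.3% of that substrate, where the flask reads 95%. In gamma the count of 0.183 keeps 83.3% of the left-handed substrate; the flask reads 83%, with 0.092% of the partner left.

Its constants stand for no real mixture; the result is computed.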